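## Structural features

The target is a 1H-indole, a benzene ring fused along the C3a–C7a bond to a pyrrole ring, with no side chain and no stereocenter, so no stereochemical relationship has to be set. All four substituents are bromine atoms, at C2 and C3 of the pyrrole ring and at C4 and C7 of the benzene ring, the latter two para to each other and each ortho to a ring-fusion carbon. The fragile elements are the N–H 2,3-dibromopyrrole unit, which is sensitive to acid, light and oxidants, and the four C–Br bonds, which exclude alkyllithium exchange, zerovalent palladium, dissolving metals and hydrogenolysis. The real difficulty is regiochemical, because electrophilic bromination of an indole goes to C3, then C2, then C5 and C6, and not selectively to C4 and C7. The benzenoid bromines must therefore come in with a benzene building block, and the pyrrole ring must be built onto it. The key step uses the fact that C7a (bearing N1) and C3a (bearing C3) are adjacent carbons flanked by C7–Br and C4–Br, which is the pattern of a nitrogen nucleophile and a carbon electrophile added across the triple bond of symmetric 3,6-dibromobenzyne. Because that aryne is symmetric, N1–C7a and C3–C3a can form in either orientation with the same result, and the C3 carbonyl left by the ring closure is the handle for the C3 bromine.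

## Logic of the disconnections

**17 ⇒ 16.** The C2–Br bond is cut first. With C3 already brominated, an electrophilic bromine source can only end at C2 of the free N–H pyrrole ring. Doing this last keeps the acid- and light-sensitive N–H 2,3-dibromopyrrole unit out of every other step, so the gain is mainly in robustness of the intermediates. The forward step needs one equivalent of a mild reagent and must leave C5 and C6 alone, which the flanking bromines should ensure.

**16 ⇒ 15.** The N–H is traced back to an N–S bond. The sulfonyl group is needed for ring construction and protects the earlier intermediates from oxidation. It is removed before the last bromination because the free indole reacts with a mild electrophile, whereas the sulfonylated ring would need metalation next to C3–Br. The skeleton is not simplified here; the forward cleavage must be nucleophilic and not reductive, so that three C–Br bonds survive.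

**15 ⇒ 14.** C3–Br is exchanged for the C3 carbonyl. The ketone is what the ring-forming step leaves at C3, and deoxybromination of an enolisable ketone both installs the bromine and aromatises the five-membered ring. This replaces a separate reduction, dehydration and bromination. The demand is that bromide is delivered to C3 through oxygen activation and that the reagent does not brominate C2 of the enol.

**14 ⇒ 8 + 11.** N1–C7a and C3–C3a are cut together. C7a and C3a are adjacent and each has a brominated neighbour, so the benzene part corresponds to 12 (released from 8), and the N1–C2–C3 unit with the right oxidation level at C3 corresponds to 11. The bicycle is reduced to a tetrasubstituted benzene and a protected glycine ester, and the symmetry of 12 removes any regiochemical question. The forward step requires that 13 acylates itself faster than it is protonated or loses bromide.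

**8 ⇒ 6.** The aryl O–S bond is cut and the oxygen is returned to a carbamate, passing through 7. An ortho-silyl aryl triflate releases the aryne with fluoride under conditions that leave C–Br bonds and the ester of 11 untouched. A secondary (N–H) carbamate is chosen over a tertiary one because it fragments under mild amine base. Cleavage and triflation can then share one flask, 7 is not isolated, and the sequence to 8 is three steps. The forward step must triflate a phenoxide crowded by SiMe3 and Br without protodesilylation.

**6 ⇒ 2.** The C–Si bond is cut. The carbon that must carry silicon lies between the carbamate oxygen and a bromine and is the most acidic ring position. Directed ortho-metalation with a lithium amide, which does not exchange bromine, reaches it selectively. The forward step must trap 4 at once, so the silyl chloride is present during deprotonation, and the N–H must be masked in the flask as 3.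

**2 ⇒ 1.** The carbamate C–O bond is cut, giving commercial 1, in which both bromines already stand para to each other and in the right relation to oxygen. The forward carbamoylation is an addition without by-product.

**11 ⇒ 9 + 10.** The N–S bond is cut, giving two commodity chemicals. The forward sulfonylation only needs enough base to free the amine from its salt.

## Other disconnections considered

Alternative 1: The cut runs through the carbocycle at C3a–C4 and C7–C7a, so the benzene ring would be built onto a preformed five-membered nitrogen ring.
- Forward key step: 2,5-dibromothiophene 1,1-dioxide A2 would act as an electron-poor diene and tert-butyl 2,3-dihydro-1H-pyrrole-1-carboxylate A3 as an electron-rich enecarbamate dienophile in an inverse-demand [4+2] cycloaddition. Cheletropic extrusion of the sulfonyl bridge from the adduct would leave tert-butyl 4,7-dibromo-2,3,3a,7a-tetrahydroindole-1-carboxylate A1 as a cis-fused, racemic diene. Dehydrogenation of both rings and carbamate removal would then lead to 4,7-dibromo-1H-indole A4 and two electrophilic brominations (C3, then C2) would finish.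
- In its favour: diene A2 and dienophile A3 are electronically matched. Both benzenoid bromines arrive in one symmetric component, so no regiochemical issue arises (equal to the chosen plan). No carbanion ever sits next to a C–Br bond (better than the chosen plan, whose 13 can in principle expel bromide). About six operations are needed against eight (better on step economy).
- Against it: A2 requires a powerful electrophilic oxidant for its preparation and, like other thiophene dioxides, tends to dimerise. The two stereocenters of A1 would be made only to be destroyed. Compound A1 could also aromatise by dehydrobromination after a hydrogen shift instead of by dehydrogenation, which would erase a bromine the plan exists to place. No handle is left at C3, so both pyrrole bromines would depend on electrophilic substitution of A4 alone.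
- Comparison: the alternative is shorter and avoids the ortho-bromo carbanion. The chosen plan keeps the arene aromatic throughout, so no bromine can be lost in an aromatisation, and it delivers oxygen at C3 where bromine is required.

Alternative 2: The cut is the N1–C7a bond alone.
- Forward key step: 2,5-dibromobenzaldehyde A5 would be condensed with methyl azidoacetate A6 under alkoxide base (Knoevenagel-type condensation) to give methyl (Z)-2-azido-3-(2,5-dibromophenyl)acrylate A7 as the precursor. Heating A7 in a high-boiling aromatic hydrocarbon (Hemetsberger–Knittel synthesis) would cause denitrogenation to a vinyl nitrene (or its 2H-azirine equivalent), which closes onto the ortho C–H carbon and forms methyl 4,7-dibromo-1H-indole-2-carboxylate A8 as the product of the key step.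
- In its favour: A5 carries bromine on one ortho carbon, so only one ortho C–H is available and the 4,7-pattern is certain (equal to the chosen plan). The indole nucleus would be reached in two steps from cheap materials, without N-protection, by very well established chemistry (better in precedent for the ring closure).
- Against it: A6 and A7 are low-molecular-weight organic azides, and A7 must be heated to decomposition, a real hazard on scale. The ester carbon at C2 of A8 is not in the target. It would have to be removed by saponification and decarboxylation, which leads to A4 again, or replaced by bromine in a halodecarboxylation, at temperatures that threaten aryl C–Br bonds. C3 again has no handle.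
- Comparison: condensation, thermolysis, saponification, decarboxylation and two brominations make about six steps, fewer than eight (better on step count). The alternative excises a carbon atom and is less safe. The chosen plan forms two ring bonds in its key operation where this one forms one, and leaves a useful oxygen at C3 where this one leaves a superfluous carbon at C2.

Alternative 3: The cuts are C3–C3a and N1–C2.
- Forward key step: 2,5-dibromoaniline A9 would be N-chlorinated with an alkyl hypochlorite and combined with ethyl 2-(methylthio)acetate A10 to an azasulfonium salt. Amine base would give the ylide, which rearranges by a [2,3]-sigmatropic (Sommelet–Hauser-type) shift onto the ortho carbon (Gassman oxindole synthesis). Acid would then close the lactam, so that racemic 4,7-dibromo-3-(methylthio)indolin-2-one A11 results. Reductive removal of sulfur would give 4,7-dibromoindolin-2-one A12 as the next intermediate, deoxybromination of its lactam carbonyl would give 2,4,7-tribromo-1H-indole A13 and bromination at C3 would finish.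
- In its favour: it is a one-flask ring synthesis from a cheap aniline. The rearrangement can only go to the single free ortho carbon of A9 (equal in regiochemical certainty). The C2 lactam carbonyl of A12 is a handle for C2–Br in the same sense in which the C3 ketone of 14 is a handle for C3–Br (equal in logic). No nitrogen protecting group is needed. Four steps are half of the chosen plan (clearly better on step economy).
- Against it: A9 is a weakly nucleophilic, ortho-hindered aniline, and its N-chloro derivative and the hypochlorite needed to make it are unpleasant to handle. Sulfur must be removed from A11 without hydrogenolysis of the aryl bromides, which excludes classical nickel desulfurisation and forces a milder thiol-exchange or zinc-based reduction. Compound A13 is an acid-sensitive N–H 2-bromoindole that would be formed under strongly acidic conditions.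
- Comparison: the sigmatropic shift is at least as dependable as aryl-anion acyl capture, and the route is much shorter. The chosen plan avoids sulfur removal on a polybrominated arene and reaches the stable N-protected intermediate 15 before the sensitive N–H stage.

Key step: step 5

Remark on the chemistry: LiN(iPr)2 is taken as a commercial solution; 11 is prepared in one step although it can also be bought; the target and all route intermediates are achiral.

## Route

Step 1
Reactants: 1 2,5-dibromophenol
Product: 2 2,5-dibromophenyl N-isopropylcarbamate
Conditions: iPrNCO (1.5 equiv), Et3N (0.2 equiv), CH2Cl2, rt
Reagents that add atoms: isopropyl isocyanate, CC(C)N=C=O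
Why: Base-catalysed addition of the phenol O–H across the isocyanate (carbamoylation) proceeds without by-product; the secondary carbamate is chosen because it directs ortho-metalation once N-silylated and can later be removed by mild E1cB fragmentation.

Step 2
Reactants: 2 2,5-dibromophenyl N-isopropylcarbamate
Product: 6 3,6-dibromo-2-(trimethylsilyl)phenyl N-isopropylcarbamate, via N-silyl carbamate 3 (not isolated), via aryllithium 4 (not isolated), via bis-silyl carbamate 5 (not isolated)
Conditions: Me3SiOTf (1.1 equiv), TMEDA (1.1 equiv), Et2O, 0 °C to rt; then Me3SiCl (4 equiv), LiN(iPr)2 (3 equiv), THF, −78 °C; aq. NaHSO4 work-up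
Reagents that add atoms: chlorotrimethylsilane, C[Si](C)(C)Cl
Why: In situ N-silylation (Me3SiOTf) masks the N–H, and LiN(iPr)2, which deprotonates but does not exchange C–Br, removes the one ring proton flanked by the carbamate oxygen and a bromine (directed ortho-metalation). Me3SiCl already present traps aryllithium 4 before LiBr loss or anionic ortho-Fries migration can occur, and the N–Si bond of 5 is hydrolysed on acidic work-up.

Step 3
Reactants: 6 3,6-dibromo-2-(trimethylsilyl)phenyl N-isopropylcarbamate
Product: 8 3,6-dibromo-2-(trimethylsilyl)phenyl trifluoromethanesulfonate, via silylphenol 7 (not isolated)
Conditions: Et2NH (1.5 equiv), DBU (1.5 equiv), MeCN, 40 °C; then PhNTf2 (1.5 equiv), rt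
Reagents that add atoms: N-phenylbis(trifluoromethanesulfonimide), O=S(=O)(N(c1ccccc1)S(=O)(=O)C(F)(F)F)C(F)(F)F
Why: DBU deprotonates the carbamate N–H and the aryloxide is expelled (E1cB carbamate cleavage), with Et2NH scavenging the isocyanate as a urea. The phenoxide of 7 is then triflated in the same flask by the mild triflyl donor (O-sulfonylation), so the protodesilylation-prone free silylphenol is never handled.

Step 4
Reactants: 9 glycine methyl ester hydrochloride; 10 p-toluenesulfonyl chloride
Product: 11 methyl N-tosylglycinate (methyl N-(p-toluenesulfonyl)glycinate)
Conditions: Et3N (2.2 equiv), CH2Cl2, 0 °C to rt
Reagents that add atoms: none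
Why: N-Sulfonylation of the amine freed from its hydrochloride; the sulfonamide formed is far less nucleophilic than the amine, which prevents a second sulfonylation.

Step 5
Reactants: 8 3,6-dibromo-2-(trimethylsilyl)phenyl trifluoromethanesulfonate; 11 methyl N-tosylglycinate
Product: 14 4,7-dibromo-1-tosylindolin-3-one, via aryne 12 (not isolated), via aryl anion 13 (not isolated)
Conditions: CsF (3 equiv), THF, 65 °C; 11 in slight excess (1.3 equiv)
Reagents that add atoms: none
Why: Fluoride attacks silicon of 8 and triflate departs from the neighbouring carbon, releasing aryne 12 slowly because CsF is only sparingly soluble in THF. The sulfonamide anion of 11 (formed by fluoride or by the methoxide released later) adds to one end of the strained triple bond, which makes N1–C7a and places the negative charge on the neighbouring carbon (aryl anion 13), where the adjacent C–Br bond stabilises it inductively. The carbanion then attacks the ester carbonyl two atoms away in a 5-exo-trig acyl substitution that forms C3–C3a, closes the five-membered ring and expels methoxide. The closest known reaction type is the fluoride-induced annulation of arynes with N-sulfonyl α-amino carbonyl compounds and with ortho-heteroatom-substituted benzoates (heteroatom arylation followed by carbonyl capture of the aryl anion). No stereocenter is formed. No regioselectivity is required, because 12 has a mirror plane through the triple bond and both orientations of addition put bromine at C4 and C7. The selectivity that is required is kinetic: acylation of 13 must be faster than its protonation or loss of the flanking bromide, which is favoured by the five-membered intramolecular trajectory, by THF in place of a C–H acidic solvent and by the absence of any proton source stronger than the sulfonamide. Keeping 11 in excess and the aryne concentration low should also protect the enolisable product from further arylation.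

Step 6
Reactants: 14 4,7-dibromo-1-tosylindolin-3-one
Product: 15 3,4,7-tribromo-1-tosyl-1H-indole
Conditions: P(OPh)3 (1.2 equiv), Br2 (1.2 equiv), CH2Cl2, −60 °C; then 14, Et3N (1.5 equiv), −60 °C to reflux
Reagents that add atoms: bromotriphenoxyphosphonium bromide (triphenyl phosphite dibromide, formed in the flask from triphenyl phosphite and Br2), Br[P+](Oc1ccccc1)(Oc1ccccc1)Oc1ccccc1.[Br-]
Why: Halophosphonium deoxybromination of an enolisable ketone to a vinyl bromide: the carbonyl oxygen is activated on phosphorus, bromide is delivered to C3, and Et3N removes a C2 proton with loss of triphenyl phosphate. The elimination is driven here by formation of the aromatic pyrrole ring, and the N-tosyl group prevents oxidative dimerisation of the indoxyl.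

Step 7
Reactants: 15 3,4,7-tribromo-1-tosyl-1H-indole
Product: 16 3,4,7-tribromo-1H-indole
Conditions: NaOH (3 equiv), THF/MeOH/H2O, 50 °C; aq. NH4Cl
Reagents that add atoms: none
Why: Nucleophilic cleavage of the N–S bond by hydroxide (sulfonamide hydrolysis); the tribrominated indolide is a good leaving group and the peri bromine at C7 strains the sulfonamide, so mild non-reductive conditions should suffice and all C–Br bonds stay intact.

Step 8
Reactants: 16 3,4,7-tribromo-1H-indole
Product: 17 2,3,4,7-tetrabromo-1H-indole
Conditions: NBS (1.05 equiv), DMF, 0 °C to rt, dark
Reagents that add atoms: N-bromosuccinimide, O=C1CCC(=O)N1Br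
Why: Electrophilic bromination of a 3-substituted N–H indole: with C3 occupied the bromine ends at C2 (direct attack, or ipso attack at C3 followed by a 1,2-shift) and rearomatisation gives the 2,3-dibromide. C5 and C6 are deactivated by the flanking bromines, so one equivalent should stop at the target.

## Compound list

1 | 2,5-dibromophenol | Oc1cc(Br)ccc1Br | starting material
2 | 2,5-dibromophenyl N-isopropylcarbamate | CC(C)NC(=O)Oc1cc(Br)ccc1Br | intermediate
3 | 2,5-dibromophenyl N-isopropyl-N-(trimethylsilyl)carbamate (not isolated) | CC(C)N(C(=O)Oc1cc(Br)ccc1Br)[Si](C)(C)C | intermediate
4 | 3,6-dibromo-2-lithiophenyl N-isopropyl-N-(trimethylsilyl)carbamate (not isolated) | CC(C)N(C(=O)Oc1c([Li])c(Br)ccc1Br)[Si](C)(C)C | intermediate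
5 | 3,6-dibromo-2-(trimethylsilyl)phenyl N-isopropyl-N-(trimethylsilyl)carbamate (not isolated) | CC(C)N(C(=O)Oc1c([Si](C)(C)C)c(Br)ccc1Br)[Si](C)(C)C | intermediate
6 | 3,6-dibromo-2-(trimethylsilyl)phenyl N-isopropylcarbamate | CC(C)NC(=O)Oc1c([Si](C)(C)C)c(Br)ccc1Br | intermediate
7 | 3,6-dibromo-2-(trimethylsilyl)phenol (not isolated, present as its DBU salt) | C[Si](C)(C)c1c(Br)ccc(Br)c1O | intermediate
8 | 3,6-dibromo-2-(trimethylsilyl)phenyl trifluoromethanesulfonate | C[Si](C)(C)c1c(Br)ccc(Br)c1OS(=O)(=O)C(F)(F)F | intermediate
9 | glycine methyl ester hydrochloride | Cl.COC(=O)CN | starting material
10 | p-toluenesulfonyl chloride | Cc1ccc(cc1)S(Cl)(=O)=O | starting material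
11 | methyl N-tosylglycinate | COC(=O)CNS(=O)(=O)c1ccc(C)cc1 | intermediate
12 | 3,6-dibromobenzyne (1,4-dibromo-2,3-didehydrobenzene, not isolated) | BrC1=CC=C(Br)C#C1 | intermediate
13 | cesium 3,6-dibromo-2-[N-(2-methoxy-2-oxoethyl)-N-tosylamino]benzen-1-ide (aryl anion, not isolated) | COC(=O)CN(c1[c-]c(Br)ccc1Br)S(=O)(=O)c1ccc(C)cc1.[Cs+] | intermediate
14 | 4,7-dibromo-1-tosylindolin-3-one | Cc1ccc(cc1)S(=O)(=O)N1CC(=O)c2c(Br)ccc(Br)c21 | intermediate
15 | 3,4,7-tribromo-1-tosyl-1H-indole | Cc1ccc(cc1)S(=O)(=O)n1cc(Br)c2c(Br)ccc(Br)c21 | intermediate
16 | 3,4,7-tribromo-1H-indole | Brc1c[nH]c2c(Br)ccc(Br)c12 | intermediate
17 | 2,3,4,7-tetrabromo-1H-indole | Brc1[nH]c2c(Br)ccc(Br)c2c1Br | target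

## Step count and least certain steps

Total: 8 steps. Longest linear sequence: 7 steps (steps 1, 2, 3, 5, 6, 7, 8, from 1 to 17); step 4 is a one-step side branch.

**Step 5 (key step).** Most likely failure: proton transfer to carbanion 13 or expulsion of the neighbouring bromide outruns the ring-closing acylation. The proton could come from the α-CH2 of a second molecule of 11, from the acidic C2–H of the product, or from adventitious water. Amination would then occur without ring closure, or material would drain into a second aryne and its oligomers. Arylation of the enolisable product by excess aryne and an anionic triflyl shift in 8 are lesser risks. Fallback: the two bonds are made in separate steps. Setting out from 8 and 11, the aryne amination is run deliberately as a simple N-arylation with a proton source at hand (CsF, MeCN, rt) to give methyl N-(2,5-dibromophenyl)-N-tosylglycinate F1. Saponification (LiOH, THF/H2O) gives N-(2,5-dibromophenyl)-N-tosylglycine F2. Intramolecular Friedel–Crafts acylation (P2O5 in MeSO3H, 60–80 °C) then closes C3–C3a at the only free position ortho to nitrogen and returns to 14. The ring is deactivated by two bromines, so this closure will be slow, but it is an electrophilic process in which neither protonation nor bromide loss can interfere.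

**Step 6.** Most likely failure: the easily formed enol of 14 is captured on oxygen without onward substitution, or is brominated at C2 by the electrophilic phosphonium bromide, instead of taking up bromide at C3. Both follow from the unusual acidity of the protons between the ketone and the sulfonamide nitrogen. Fallback: setting out from 14, reduction (NaBH4, MeOH/THF, 0 °C) gives racemic 4,7-dibromo-1-tosylindolin-3-ol F3. Acid-catalysed dehydration (TsOH, toluene, 80 °C) gives 4,7-dibromo-1-tosyl-1H-indole F4. Electrophilic bromination (Br2, CH2Cl2, 0 °C to rt) takes place at C3 and returns to 15.

**Step 2.** Most likely failure: incomplete N-silylation lets the amide base deprotonate nitrogen, after which the carbamate fragments to phenoxide and isocyanate. If trapping is slow, aryllithium 4 can also lose LiBr to an aryne, or the carbamoyl group can migrate to carbon (anionic ortho-Fries shift). Fallback: silicon is delivered intramolecularly and no carbamate is used. Setting out from 1, O-silylation with hexamethyldisilazane gives (2,5-dibromophenoxy)trimethylsilane F5. LiN(iPr)2 (THF, −78 °C to 0 °C) deprotonates between oxygen and bromine, and the silyl group migrates from oxygen to carbon (retro-Brook 1,3-shift) to give the lithium phenoxide of 7. Triflation with PhNTf2 in the same flask, as in the second half of step 3, returns to the route at 8.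

**Step 8.** Most likely failure: substitution is slow on a ring deactivated by three bromines. Forcing conditions would then invite hydrolysis of the N–H 2-bromoindole to an oxindole by traces of HBr and moisture, or a further bromination. Fallback: C2 is brominated before the nitrogen is freed. Setting out from 15, deprotonation at C2 with LiN(iPr)2 (THF, −78 °C; directed by the sulfonyl group, no C–Br exchange) and quench with BrCCl2CCl2Br gives 2,3,4,7-tetrabromo-1-tosyl-1H-indole F6. Cleavage with NaOH as in step 7 returns to 17.

## Further compounds

F1 | step 5 | methyl N-(2,5-dibromophenyl)-N-tosylglycinate | COC(=O)CN(c1cc(Br)ccc1Br)S(=O)(=O)c1ccc(C)cc1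
F2 | step 5 | N-(2,5-dibromophenyl)-N-tosylglycine | OC(=O)CN(c1cc(Br)ccc1Br)S(=O)(=O)c1ccc(C)cc1
F3 | step 6 | 4,7-dibromo-1-tosylindolin-3-ol (racemic) | Cc1ccc(cc1)S(=O)(=O)N1CC(O)c2c(Br)ccc(Br)c21
F4 | step 6 | 4,7-dibromo-1-tosyl-1H-indole | Cc1ccc(cc1)S(=O)(=O)n1ccc2c(Br)ccc(Br)c21
F5 | step 2 | (2,5-dibromophenoxy)trimethylsilane | C[Si](C)(C)Oc1cc(Br)ccc1Br
F6 | step 8 | 2,3,4,7-tetrabromo-1-tosyl-1H-indole | Cc1ccc(cc1)S(=O)(=O)n1c(Br)c(Br)c2c(Br)ccc(Br)c21
A1 | alternative 1 | tert-butyl cis-4,7-dibromo-2,3,3a,7a-tetrahydroindole-1-carboxylate (racemic, one enantiomer drawn) | CC(C)(C)OC(=O)N1CC[C@@H]2C(Br)=CC=C(Br)[C@H]12
A2 | alternative 1 | 2,5-dibromothiophene 1,1-dioxide | O=S1(=O)C(Br)=CC=C1Br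
A3 | alternative 1 | tert-butyl 2,3-dihydro-1H-pyrrole-1-carboxylate | CC(C)(C)OC(=O)N1CCC=C1
A4 | alternative 1 | 4,7-dibromo-1H-indole | Brc1ccc(Br)c2[nH]ccc12
A5 | alternative 2 | 2,5-dibromobenzaldehyde | O=Cc1cc(Br)ccc1Br
A6 | alternative 2 | methyl azidoacetate | COC(=O)CN=[N+]=[N-]
A7 | alternative 2 | methyl (Z)-2-azido-3-(2,5-dibromophenyl)acrylate | COC(=O)/C(N=[N+]=[N-])=C/c1cc(Br)ccc1Br
A8 | alternative 2 | methyl 4,7-dibromo-1H-indole-2-carboxylate | COC(=O)c1cc2c(Br)ccc(Br)c2[nH]1
A9 | alternative 3 | 2,5-dibromoaniline | Nc1cc(Br)ccc1Br
A10 | alternative 3 | ethyl 2-(methylthio)acetate | CCOC(=O)CSC
A11 | alternative 3 | 4,7-dibromo-3-(methylthio)indolin-2-one (racemic) | CSC1C(=O)Nc2c(Br)ccc(Br)c12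
A12 | alternative 3 | 4,7-dibromoindolin-2-one | O=C1Cc2c(Br)ccc(Br)c2N1
A13 | alternative 3 | 2,4,7-tribromo-1H-indole | Brc1cc2c(Br)ccc(Br)c2[nH]1
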